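## Retrosynthetic overview

- Numbering: C1 is the methyl-bearing quaternary fusion carbon, C2 the OAc carbon, C3 a CH2, C4 the isopropyl carbinol, C5 the fusion CH, C6 the anisoate carbon, C7 a CH2, C8(Me)=C9 the alkene, C10 a CH2; β is the face of the C1 methyl, α the opposite face.
- Feature used: quaternary C1 lies β to C4 across the C1–C5 bond shared by the five- and seven-membered rings, and C5 also carries the C6 oxygen. With C4 and C6 as ketones and C5=C1 unsaturated, a vinyl group on C4 gives a chelatable, polarised divinyl ketone.
- Late disconnections: C6 anisoate and C2 acetate by acylation; the C6 carbinol by reduction of a C6 ketone directed by the C4 hydroxyl; C4–iPr by organocerium addition to a C4 ketone; C2–O by conjugate borylation–oxidation of the C2=C3 enone.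
- Key disconnection: C1–C2, by Nazarov 4π electrocyclisation of 2-acryloyl-3,6-dimethylcyclohepta-2,5-dienone; the five-membered ring is formed second, on the finished seven-membered ring.
- Seven-membered ring: Birch reduction of 2,5-dimethylanisole and dibromocarbene ring expansion. This gives the 2-bromo dienone directly, so no separate α-halogenation is needed and the bromide serves as the handle for the carbonylative Stille coupling.

Key step: step 5

Assumption: one enantiomer of the tBu-box copper complex is taken to give the (1S) dione 9; which one is to be established on the first run.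

## Route

Step 1
Reactants: 1 (2,5-dimethylanisole)
Product: 2 Birch diene (1-methoxy-2,5-dimethylcyclohexa-1,4-diene)
Conditions: Li, NH3(l)/THF, tBuOH, −78 °C; MeOH quench
Reagents that add atoms: none
Why: Birch reduction leaves the donor-substituted carbons sp2, so the 1,4-diene should carry a tetrasubstituted enol ether alkene (C–OMe=C–Me) and a separate trisubstituted alkene.

Step 2
Reactants: 2 Birch diene; 3 bromoform
Product: 4 dibromocyclopropane (7,7-dibromo-1-methoxy-3,6-dimethylbicyclo[4.1.0]hept-3-ene, racemic)
Conditions: CHBr3 (1.05 equiv), KOtBu, pentane, −30 → 0 °C; used crude and cold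
Reagents that add atoms: bromoform (compound 3), BrC(Br)Br
Why: Dihalocarbene cyclopropanation, in which the electrophilic carbene should select the electron-rich enol ether alkene over the trialkyl alkene when one equivalent is used at low temperature.

Step 3
Reactants: 4 dibromocyclopropane
Product: 5 bromo dienone (2-bromo-3,6-dimethylcyclohepta-2,5-dien-1-one)
Conditions: AgOAc (1.2 equiv), acetone/H2O 9:1, 0 °C → rt, dark
Reagents that add atoms: water, O
Why: Silver-assisted disrotatory opening of the gem-dibromocyclopropane gives a methoxy-stabilised allyl cation whose hydrolysis gives the ring-expanded 2-bromo enone, and the acetate buffer should keep the skipped diene out of conjugation and prevent HBr loss to a tropone.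

Step 4
Reactants: 5 bromo dienone; 6 tributyl(vinyl)stannane; 7 carbon monoxide
Product: 8 Nazarov precursor (2-acryloyl-3,6-dimethylcyclohepta-2,5-dien-1-one)
Conditions: Pd2(dba)3 (2.5 mol %), Xantphos (6 mol %), CO (3 atm), BHT (cat.), dioxane, 60 °C
Reagents that add atoms: tributyl(vinyl)stannane (compound 6), C=C[Sn](CCCC)(CCCC)CCCC; carbon monoxide (compound 7), [C-]#[O+]
Why: Carbonylative Stille coupling, in which the activated vinyl bromide adds to zerovalent palladium, CO inserts, and the vinylstannane transmetallates before reductive elimination; CO pressure and the wide-bite-angle ligand should favour acyl capture over direct vinylation.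

Step 5
Reactants: 8 Nazarov precursor
Product: 9 (1S)-hydroazulene-4,6-dione (C1 quaternary with methyl β, C2=C3 enone, C4 and C6 ketones, C8(Me)=C9; C5–H mobile and partly enolised)
Conditions: [Cu(tBu-box)](SbF6)2 (20 mol %, from CuCl2, AgSbF6 and the ligand antipode that furnishes (1S)-9), CH2Cl2/HFIP 4:1, 0.02 M, 0 °C → rt
Reagents that add atoms: none
Why: Both carbonyl oxygens on C5 (C4=O and C6=O) bind the divalent copper centre, which holds the dienone in the s-trans/s-trans shape and generates the 3-oxidopentadienyl cation C2–C3–C4–C5–C1 with most of the charge on tertiary C1. Conrotatory 4π electrocyclisation then joins C1 to C2 and closes the five-membered ring (formally 5-endo); the copper-bound oxyallyl cation can lose a proton only from C2, so the alkene should land at C2=C3, and HFIP should protonate the diketonate to release 9 and the catalyst. The closest known reaction type is the Lewis-acid-catalysed Nazarov cyclisation of α-acyl and α-alkoxycarbonyl divinyl ketones, including copper bis(oxazoline) and pybox variants. C1 is the only centre fixed here, and its configuration follows from the sense of conrotation, which the C2-symmetric ligand should dictate by shielding one face of the planar chelate against the rising vinyl terminus; C5 stays mobile as a 1,3-dicarbonyl CH. The step needs cyclisation to win over vinyl ketone polymerisation and over migration of the skipped C8=C9 alkene, which the bidentate activation, the lack of an inward substituent on the vinyl terminus (only H faces the C1 methyl) and dilute, base-free conditions should secure.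

Step 6
Reactants: 9 hydroazulene-4,6-dione
Product: 10 trans-fused 6β-hydroxy enone (H5 α, C6–OH β, C2=C3–C4=O retained)
Conditions: Zn(BH4)2 (0.6 equiv), Et2O, −40 → −20 °C; then H2O
Reagents that add atoms: none
Why: Chelation-controlled borohydride reduction of an α-substituted β-diketone under Curtin–Hammett conditions, in which only the C5 epimer with H5 axial to both rings (trans fusion) can hold both carbonyls in the zinc chelate, hydride should go to the non-conjugated C6 carbonyl from the α face away from the C1 methyl, and the C6 configuration is of no consequence because C6 is returned to the ketone in step 14.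

Step 7
Reactants: 10 6β-hydroxy enone
Product: 11 6β-TBS ether of the enone
Conditions: TBSOTf, 2,6-lutidine, CH2Cl2, −78 °C
Reagents that add atoms: tert-butyldimethylsilyl triflate, CC(C)(C)[Si](C)(C)OS(=O)(=O)C(F)(F)F
Why: Silylation of a hindered secondary alcohol with a silyl triflate and a weak, hindered base, which should leave the C5 centre untouched and block retro-aldol and dehydration pathways.

Step 8
Reactants: 11 silyloxy enone
Product: 13 2α-hydroxy-4-ketone (C2–OH α, C6–OTBS β, H5 α), via pinacol boronate 12 (not isolated)
Conditions: B2pin2, CuCl (5 mol %), DPEphos (5 mol %), NaOtBu (10 mol %), MeOH (2 equiv), THF, rt; then NaBO3·4H2O, THF/H2O, 0 °C → rt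
Reagents that add atoms: bis(pinacolato)diboron, CC1(C)OB(OC1(C)C)B1OC(C)(C)C(C)(C)O1; sodium perborate, [Na+].[O-]OB=O
Why: Copper-catalysed conjugate borylation places boron on the β-carbon C2 from the α face, anti to the pseudo-axial C1 methyl of the trans-fused bicycle, and perborate oxidation of the C–B bond with retention should give the 2α-alcohol.

Step 9
Reactants: 13 2α-hydroxy-4-ketone
Product: 14 bis-silyl ketone (C2–OTES α, C6–OTBS β, C4 ketone)
Conditions: TESCl, imidazole, CH2Cl2, 0 °C
Reagents that add atoms: chlorotriethylsilane, CC[Si](Cl)(CC)CC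
Why: Standard silylation, chosen so that the small TES ether on the α face hinders the coming addition as little as possible and can later be removed in the presence of the TBS ether.

Step 10
Reactants: 14 bis-silyl ketone; 15 isopropylmagnesium chloride
Product: 16 tertiary carbinol (C4–OH β, C4–iPr α, C2–OTES α, C6–OTBS β)
Conditions: iPrMgCl, CeCl3 (anhydrous, 1.5 equiv each), THF, −78 → −40 °C; then H2O
Reagents that add atoms: isopropylmagnesium chloride (compound 15), CC(C)[Mg]Cl
Why: Organocerium 1,2-addition to an enolisable ketone, with the weakly basic cerium reagent suppressing enolisation and β-silyloxy elimination, and attack expected from the α face because the β face of C4 is blocked by the pseudo-axial C1 methyl and the axial C6 silyloxy group.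

Step 11
Reactants: 16 tertiary carbinol
Product: 17 2α,4β-diol 6β-TBS ether
Conditions: PPTS (cat.), MeOH/CH2Cl2, 0 °C
Reagents that add atoms: none
Why: Acid-catalysed methanolysis should cleave the TES ether selectively over the far more hindered and less labile TBS ether without ionising the tertiary alcohol.

Step 12
Reactants: 17 diol; 18 acetic anhydride
Product: 19 2α-acetate (C4–OH free, C6–OTBS β)
Conditions: Ac2O, DMAP (cat.), pyridine, CH2Cl2, rt
Reagents that add atoms: acetic anhydride (compound 18), CC(=O)OC(C)=O
Why: DMAP-catalysed acetylation should take the secondary C2 alcohol and leave the tertiary C4 alcohol unreacted.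

Step 13
Reactants: 19 acetate TBS ether
Product: 20 2α-acetoxy-4β,6β-diol
Conditions: HF·pyridine, pyridine/THF, 0 °C → rt
Reagents that add atoms: none
Why: Fluoride-driven desilylation under buffered, non-basic conditions should free the C6 alcohol without acetate cleavage or migration.

Step 14
Reactants: 20 2α-acetoxy-4β,6β-diol
Product: 21 β-hydroxy ketone (C6 ketone, C4–OH β, C2–OAc α, H5 α)
Conditions: Dess–Martin periodinane, pyridine, CH2Cl2, 0 °C → rt
Reagents that add atoms: none
Why: Dess–Martin oxidation takes the secondary alcohol only, the pyridine buffer should prevent dehydration of the tertiary aldol and migration of the β,γ-alkene, and C5 next to a seven-ring ketone is expected to stay trans.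

Step 15
Reactants: 21 β-hydroxy ketone
Product: 22 2α-acetoxy-4β,6α-diol
Conditions: Me4NBH(OAc)3, MeCN/AcOH 1:1, −30 → −20 °C
Reagents that add atoms: none
Why: Evans–Saksena hydroxyl-directed reduction, in which the C4 alkoxy(acetoxy)borohydride delivers hydride within a six-membered transition state to the β face of C6 (the face of the C4 oxygen), so the 1,3-anti diol with the equatorial 6α-hydroxyl should result.

Step 16
Reactants: 22 2α-acetoxy-4β,6α-diol; 23 4-methoxybenzoyl chloride
Product: 24 target (2α-acetoxy-4β-hydroxy-6α-(4-methoxybenzoyloxy) compound, CNP0171090.1)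
Conditions: 4-MeOC6H4COCl, Et3N, DMAP (cat.), CH2Cl2, rt
Reagents that add atoms: 4-methoxybenzoyl chloride (compound 23), COc1ccc(C(=O)Cl)cc1
Why: DMAP-catalysed acylation of the secondary equatorial C6 alcohol, with the tertiary C4 alcohol too hindered to react and the C2 acetate unaffected.

## Compound list

1 | 2,5-dimethylanisole | COc1cc(C)ccc1C | starting material
2 | 1-methoxy-2,5-dimethylcyclohexa-1,4-diene | COC1=C(C)CC=C(C)C1 | intermediate
3 | bromoform | BrC(Br)Br | starting material
4 | 7,7-dibromo-1-methoxy-3,6-dimethylbicyclo[4.1.0]hept-3-ene (racemic) | COC12CC(C)=CCC1(C)C2(Br)Br | intermediate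
5 | 2-bromo-3,6-dimethylcyclohepta-2,5-dien-1-one | O=C1C(Br)=C(C)CC=C(C)C1 | intermediate
6 | tributyl(vinyl)stannane | C=C[Sn](CCCC)(CCCC)CCCC | starting material
7 | carbon monoxide | [C-]#[O+] | starting material
8 | 2-acryloyl-3,6-dimethylcyclohepta-2,5-dien-1-one | C=CC(=O)C1=C(C)CC=C(C)CC1=O | intermediate
9 | (1S)-hydroazulene-4,6-dione, C1 methyl β, C2=C3 enone, C8(Me)=C9, C5 mobile | O=C1CC(C)=CC[C@@]2(C)C=CC(=O)C12 | intermediate
10 | trans-fused 6β-hydroxy enone (H5 α, C2=C3–C4=O) | O[C@@H]1CC(C)=CC[C@@]2(C)C=CC(=O)[C@H]12 | intermediate
11 | 6β-TBS ether of enone 10 | CC(C)(C)[Si](C)(C)O[C@@H]1CC(C)=CC[C@@]2(C)C=CC(=O)[C@H]12 | intermediate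
12 | 2α-pinacolboryl-4-ketone, 6β-OTBS (not isolated) | CC(C)(C)[Si](C)(C)O[C@@H]1CC(C)=CC[C@@]2(C)[C@@H](B3OC(C)(C)C(C)(C)O3)CC(=O)[C@H]12 | intermediate
13 | 2α-hydroxy-4-ketone, 6β-OTBS | CC(C)(C)[Si](C)(C)O[C@@H]1CC(C)=CC[C@@]2(C)[C@@H](O)CC(=O)[C@H]12 | intermediate
14 | 2α-OTES, 6β-OTBS 4-ketone | CC(C)(C)[Si](C)(C)O[C@@H]1CC(C)=CC[C@@]2(C)[C@@H](O[Si](CC)(CC)CC)CC(=O)[C@H]12 | intermediate
15 | isopropylmagnesium chloride | CC(C)[Mg]Cl | starting material
16 | 4β-hydroxy-4α-isopropyl compound, 2α-OTES, 6β-OTBS | CC(C)(C)[Si](C)(C)O[C@@H]1CC(C)=CC[C@@]2(C)[C@@H](O[Si](CC)(CC)CC)C[C@@](O)(C(C)C)[C@H]12 | intermediate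
17 | 2α,4β-diol, 6β-OTBS | CC(C)(C)[Si](C)(C)O[C@@H]1CC(C)=CC[C@@]2(C)[C@@H](O)C[C@@](O)(C(C)C)[C@H]12 | intermediate
18 | acetic anhydride | CC(=O)OC(C)=O | starting material
19 | 2α-acetate, 4β-OH, 6β-OTBS | CC(C)(C)[Si](C)(C)O[C@@H]1CC(C)=CC[C@@]2(C)[C@@H](OC(C)=O)C[C@@](O)(C(C)C)[C@H]12 | intermediate
20 | 2α-acetoxy-4β,6β-diol | O[C@@H]1CC(C)=CC[C@@]2(C)[C@@H](OC(C)=O)C[C@@](O)(C(C)C)[C@H]12 | intermediate
21 | 2α-acetoxy-4β-hydroxy-6-ketone | O=C1CC(C)=CC[C@@]2(C)[C@@H](OC(C)=O)C[C@@](O)(C(C)C)[C@H]12 | intermediate
22 | 2α-acetoxy-4β,6α-diol | O[C@H]1CC(C)=CC[C@@]2(C)[C@@H](OC(C)=O)C[C@@](O)(C(C)C)[C@H]12 | intermediate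
23 | 4-methoxybenzoyl chloride | COc1ccc(C(=O)Cl)cc1 | starting material
24 | CNP0171090.1 (2α-acetoxy-4β-hydroxy-6α-anisoyloxy compound) | COc1ccc(C(=O)O[C@H]2CC(C)=CC[C@@]3(C)[C@@H](OC(C)=O)C[C@@](O)(C(C)C)[C@H]23)cc1 | target

## Step count and risks

Total step count: 16. Longest linear sequence: 16 steps, from 2,5-dimethylanisole 1 to target 24.

Steps most likely to fail:

- **Step 5 (Nazarov).** The conrotation may run with poor torquoselectivity, or the copper may stay bound to the diketonate product so that turnover stalls. Fallback from 8: cyclise with an achiral Lewis acid (Sc(OTf)3, CH2Cl2/HFIP) to the racemic dione F1. Condense F1 with (S)-1-phenylethylamine (AcOH cat., toluene, 4 Å sieves) at the non-conjugated C6 carbonyl to give the enaminone F2 of the (1S) ring system and its diastereomer F3. Separate these by chromatography or crystallisation and hydrolyse F2 (1 M HCl, THF) to come back at 9.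

- **Step 6 (C6 reduction).** Hydride may be delivered to C4 or in conjugate fashion, or the reduction may pass through the cis-fused diketo epimer. Fallback from 9: Luche reduction (NaBH4, CeCl3·7H2O, MeOH, −78 °C) takes the conjugated C4 carbonyl first and gives the 4-hydroxy-6-ketone F4. Here C5 is α only to the cycloheptanone and should settle to the trans fusion on brief Et3N/MeOH treatment; either C4 epimer serves. NaBH4 (MeOH, −40 °C) then gives the 4,6β-diol F5, and MnO2 (CH2Cl2, rt) reoxidises only the allylic C4 alcohol, coming back at 10.

- **Step 10 (isopropyl addition).** Enolisation of the hindered ketone with loss of a β-silyloxy group, and β-hydride reduction by the secondary Grignard reagent, may outrun addition. Fallback from 14: add the smaller, less basic isopropenylmagnesium bromide with CeCl3 (THF, −78 °C) to give the isopropenyl carbinol F6. Hydrogenate its 1,1-disubstituted alkene selectively with RhCl(PPh3)3/H2 (benzene, rt), which should leave the trisubstituted ring alkene, coming back at 16.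

Further compounds
F1 | step 5 | racemic hydroazulene-4,6-dione | O=C1CC(C)=CCC2(C)C=CC(=O)C12
F2 | step 5 | C6 enaminone of (1S)-dione with (S)-1-phenylethylamine | C[C@H](NC1=C2C(=O)C=C[C@]2(C)CC=C(C)C1)c1ccccc1
F3 | step 5 | diastereomeric C6 enaminone of the (1R)-dione, discarded | C[C@H](NC1=C2C(=O)C=C[C@@]2(C)CC=C(C)C1)c1ccccc1
F4 | step 6 | trans-fused 4-hydroxy-6-ketone, C2=C3 alkene, either C4 epimer | O=C1CC(C)=CC[C@@]2(C)C=CC(O)[C@H]12
F5 | step 6 | trans-fused 4,6β-diol, C2=C3 alkene, either C4 epimer | O[C@@H]1CC(C)=CC[C@@]2(C)C=CC(O)[C@H]12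
F6 | step 10 | 4β-hydroxy-4α-isopropenyl compound, 2α-OTES, 6β-OTBS | CC(C)(C)[Si](C)(C)O[C@@H]1CC(C)=CC[C@@]2(C)[C@@H](O[Si](CC)(CC)CC)C[C@@](O)(C(C)=C)[C@H]12
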